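**Retrosynthetic overview**

- The target acetate comes from O-acetylation of the (7R,8R) alcohol; the allyl group on ring B comes from Stille allylation of an aryl bromide, placed after the hydrogenation so the allyl group is never exposed to hydrogen.
- The C8 stereocentre comes from hydrogenation of a C8=C9 aryl enol ether, steered by the free C7 hydroxyl.
- Feature the plan rests on: C8 carries the ring B ether oxygen, one hydrogen and the C9 methyl, and sits next to the C7 carbinol that bears ring A. C8 is therefore traced back to the acyl carbon of an aryl (R)-mandelate, and C9 to a methylene added by titanium carbene olefination (C8=C9 bond).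
- The aryl mandelate comes from carbodiimide esterification of (R)-O-silyl-3,4,5-trimethoxymandelic acid with 4-bromo-2,6-dimethoxyphenol; the acid comes from asymmetric transfer hydrogenation of the glyoxylate made from the aryl Grignard reagent and dimethyl oxalate.
- No ring is formed; rings A and B are bought as the bromoarene and the bromophenol.

Key step: step 6

Remark: neolignan numbering is used (C7 = acetoxy-bearing benzylic carbon, C8 = ether-bearing carbon, C9 = methyl carbon; ring A = 3,4,5-trimethoxyphenyl, ring B = 4-allyl-2,6-dimethoxyphenyl); the SMILES is read as (7R,8R), the threo isomer.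

**Route**

Step 1
Reactants: 1 5-bromo-1,2,3-trimethoxybenzene; 2 dimethyl oxalate
Product: 4 methyl 2-oxo-2-(3,4,5-trimethoxyphenyl)acetate, via 3,4,5-trimethoxyphenylmagnesium bromide 3 (not isolated)
Conditions: Mg turnings, I2 (cat.), THF, reflux; then added to 2 (2 equiv), THF, −78 → −40 °C; 1 M HCl
Reagents that add atoms: magnesium, [Mg] (kept only in intermediate 3)
Why: Grignard acylation of an oxalate diester by inverse addition should stop at the α-keto ester, because the magnesium hemiketal alkoxide holds at low temperature until the acidic quench.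

Step 2
Reactants: 4 methyl 2-oxo-2-(3,4,5-trimethoxyphenyl)acetate
Product: 5 methyl (R)-2-hydroxy-2-(3,4,5-trimethoxyphenyl)acetate
Conditions: RuCl(p-cymene)[(S,S)-TsDPEN] (1 mol %), HCO2H/Et3N (5:2), DMF, 25 °C
Reagents that add atoms: none
Why: Noyori–Ikariya asymmetric transfer hydrogenation of an aryl α-keto ester, in which the aryl ring is expected to lie under the η6-arene of the divalent ruthenium hydride so that the (S,S)-ligand delivers hydride to the Si face and sets C7 as R (the antipodal ligand would be used should the sense prove opposite; enantiopurity would be checked by chiral HPLC).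

Step 3
Reactants: 5 methyl (R)-2-hydroxy-2-(3,4,5-trimethoxyphenyl)acetate
Product: 6 methyl (R)-2-(tert-butyldimethylsilyloxy)-2-(3,4,5-trimethoxyphenyl)acetate
Conditions: TBSCl, imidazole, DMF, 25 °C
Reagents that add atoms: tert-butyldimethylsilyl chloride, CC(C)(C)[Si](C)(C)Cl
Why: Imidazole-promoted O-silylation of a secondary alcohol breaks no bond at C7, so the configuration is kept, and the silyl ether later shields the α-oxygen during acyl activation and methylenation.

Step 4
Reactants: 6 methyl (R)-2-(tert-butyldimethylsilyloxy)-2-(3,4,5-trimethoxyphenyl)acetate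
Product: 7 (R)-2-(tert-butyldimethylsilyloxy)-2-(3,4,5-trimethoxyphenyl)acetic acid
Conditions: LiOH·H2O, THF/H2O (3:1), 0 °C; then 1 M HCl to pH 3, 0 °C
Reagents that add atoms: lithium hydroxide, [Li+].[OH-]
Why: Acyl–oxygen saponification of the methyl ester at 0 °C should outrun α-deprotonation, the carboxylate once formed resists enolisation, and the silyl ether survives the brief cold acidification.

Step 5
Reactants: 7 (R)-2-(tert-butyldimethylsilyloxy)-2-(3,4,5-trimethoxyphenyl)acetic acid; 8 4-bromo-2,6-dimethoxyphenol
Product: 9 4-bromo-2,6-dimethoxyphenyl (R)-2-(tert-butyldimethylsilyloxy)-2-(3,4,5-trimethoxyphenyl)acetate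
Conditions: DCC, DMAP (0.1 equiv), CH2Cl2, 0 → 25 °C
Reagents that add atoms: none
Why: Steglich esterification, in which DMAP intercepts the O-acylisourea and the acylpyridinium acylates the hindered phenol, while low temperature and substoichiometric DMAP limit enolisation at C7.

Step 6
Reactants: 9 4-bromo-2,6-dimethoxyphenyl (R)-2-(tert-butyldimethylsilyloxy)-2-(3,4,5-trimethoxyphenyl)acetate
Product: 10 (R)-5-[2-(4-bromo-2,6-dimethoxyphenoxy)-1-(tert-butyldimethylsilyloxy)prop-2-enyl]-1,2,3-trimethoxybenzene
Conditions: Cp2TiMe2 (3 equiv), toluene/THF, 70 °C, dark; filtration through basic Al2O3 (hexane/EtOAc, 1% Et3N)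
Reagents that add atoms: dimethyltitanocene, C[Ti](C)(C1C=CC=C1)C1C=CC=C1
Why: On heating, Cp2TiMe2 loses methane to give the titanocene methylidene Cp2Ti=CH2, which adds [2+2] across the ester C=O; cycloreversion of the oxatitanacyclobutane expels titanocene oxide and leaves the C8=C9 double bond, so the aryl ester becomes the aryl enol ether. The closest known reaction type is Tebbe or Petasis methylenation of phenyl esters to α-aryloxy alkenes. No ring is closed and no stereocentre is created. The step needs carbonyl methylenation in preference to loss of the aryloxide or attack at the aryl bromide, together with retention of C7; the carbene is neutral and non-basic, so the acidic C7–H is not removed, and the bulky silyl ether keeps the α-oxygen from binding titanium or eliminating. Isolation over basic Al2O3 is meant to keep the acid-labile enol ether intact.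

Step 7
Reactants: 10 (R)-5-[2-(4-bromo-2,6-dimethoxyphenoxy)-1-(tert-butyldimethylsilyloxy)prop-2-enyl]-1,2,3-trimethoxybenzene
Product: 11 (R)-2-(4-bromo-2,6-dimethoxyphenoxy)-1-(3,4,5-trimethoxyphenyl)prop-2-en-1-ol
Conditions: TBAF (1.2 equiv), THF, 0 °C; then H2O
Reagents that add atoms: none
Why: Fluoride desilylation under basic, non-acidic conditions should free the C7 hydroxyl without hydrolysing the aryl enol ether or touching the C7 centre.

Step 8
Reactants: 11 (R)-2-(4-bromo-2,6-dimethoxyphenoxy)-1-(3,4,5-trimethoxyphenyl)prop-2-en-1-ol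
Product: 12 (1R,2R)-2-(4-bromo-2,6-dimethoxyphenoxy)-1-(3,4,5-trimethoxyphenyl)propan-1-ol
Conditions: [Rh(nbd)(dppb)]BF4 (5 mol %), H2 (50 bar), CH2Cl2, 25 °C
Reagents that add atoms: none
Why: Proposed new method: hydroxyl-directed hydrogenation with a cationic rhodium diphosphine catalyst is established for 2-substituted allylic alcohols whose olefin carries carbon substituents, whereas here the olefin is an aryl enol ether; the C7 hydroxyl should bind the cationic monovalent rhodium, the C8=C9 bond then coordinates on the same face, and hydrogen is delivered through the conformer in which C7–H lies next to the C8–OAr bond (least allylic 1,2-strain), which places the new C9 methyl anti to the hydroxyl along the ring A–C7–C8–O chain, that is threo (7R,8R), while the high hydrogen pressure is meant to suppress isomerisation of the allylic alcohol to the ketone; the closest known reaction type is the directed hydrogenation of α-(hydroxyalkyl)acrylates and 2-alkyl allylic alcohols to the anti products.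

Step 9
Reactants: 12 (1R,2R)-2-(4-bromo-2,6-dimethoxyphenoxy)-1-(3,4,5-trimethoxyphenyl)propan-1-ol; 13 allyltributylstannane
Product: 14 (1R,2R)-2-(4-allyl-2,6-dimethoxyphenoxy)-1-(3,4,5-trimethoxyphenyl)propan-1-ol
Conditions: Pd(PPh3)4 (5 mol %), toluene, 100 °C
Reagents that add atoms: none
Why: Stille coupling (oxidative addition of the aryl bromide to zerovalent palladium, allyl transfer from tin, reductive elimination) should give the allylarene; it is run on the free alcohol so that no benzylic acetate meets palladium, and after the hydrogenation, which would have reduced the allyl group.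

Step 10
Reactants: 14 (1R,2R)-2-(4-allyl-2,6-dimethoxyphenoxy)-1-(3,4,5-trimethoxyphenyl)propan-1-ol
Product: 15 (1R,2R)-2-(4-allyl-2,6-dimethoxyphenoxy)-1-(3,4,5-trimethoxyphenyl)propyl acetate
Conditions: Ac2O, pyridine, DMAP (cat.), CH2Cl2, 0 → 25 °C
Reagents that add atoms: acetic anhydride, CC(=O)OC(C)=O
Why: DMAP-catalysed O-acylation of the secondary benzylic alcohol breaks no bond at C7 or C8, so the (7R,8R) configuration is carried into the target.

**Compound list**

1 | 5-bromo-1,2,3-trimethoxybenzene | COc1cc(Br)cc(OC)c1OC | starting material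
2 | dimethyl oxalate | COC(=O)C(=O)OC | starting material
3 | 3,4,5-trimethoxyphenylmagnesium bromide | COc1cc([Mg]Br)cc(OC)c1OC | intermediate
4 | methyl 2-oxo-2-(3,4,5-trimethoxyphenyl)acetate | COC(=O)C(=O)c1cc(OC)c(OC)c(OC)c1 | intermediate
5 | methyl (R)-2-hydroxy-2-(3,4,5-trimethoxyphenyl)acetate | COC(=O)[C@H](O)c1cc(OC)c(OC)c(OC)c1 | intermediate
6 | methyl (R)-2-(tert-butyldimethylsilyloxy)-2-(3,4,5-trimethoxyphenyl)acetate | COC(=O)[C@H](O[Si](C)(C)C(C)(C)C)c1cc(OC)c(OC)c(OC)c1 | intermediate
7 | (R)-2-(tert-butyldimethylsilyloxy)-2-(3,4,5-trimethoxyphenyl)acetic acid | OC(=O)[C@H](O[Si](C)(C)C(C)(C)C)c1cc(OC)c(OC)c(OC)c1 | intermediate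
8 | 4-bromo-2,6-dimethoxyphenol | COc1cc(Br)cc(OC)c1O | starting material
9 | 4-bromo-2,6-dimethoxyphenyl (R)-2-(tert-butyldimethylsilyloxy)-2-(3,4,5-trimethoxyphenyl)acetate | COc1cc(Br)cc(OC)c1OC(=O)[C@H](O[Si](C)(C)C(C)(C)C)c1cc(OC)c(OC)c(OC)c1 | intermediate
10 | (R)-5-[2-(4-bromo-2,6-dimethoxyphenoxy)-1-(tert-butyldimethylsilyloxy)prop-2-enyl]-1,2,3-trimethoxybenzene | COc1cc(Br)cc(OC)c1OC(=C)[C@H](O[Si](C)(C)C(C)(C)C)c1cc(OC)c(OC)c(OC)c1 | intermediate
11 | (R)-2-(4-bromo-2,6-dimethoxyphenoxy)-1-(3,4,5-trimethoxyphenyl)prop-2-en-1-ol | COc1cc(Br)cc(OC)c1OC(=C)[C@H](O)c1cc(OC)c(OC)c(OC)c1 | intermediate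
12 | (1R,2R)-2-(4-bromo-2,6-dimethoxyphenoxy)-1-(3,4,5-trimethoxyphenyl)propan-1-ol | COc1cc(Br)cc(OC)c1O[C@H](C)[C@H](O)c1cc(OC)c(OC)c(OC)c1 | intermediate
13 | allyltributylstannane | C=CC[Sn](CCCC)(CCCC)CCCC | starting material
14 | (1R,2R)-2-(4-allyl-2,6-dimethoxyphenoxy)-1-(3,4,5-trimethoxyphenyl)propan-1-ol | C=CCc1cc(OC)c(O[C@H](C)[C@H](O)c2cc(OC)c(OC)c(OC)c2)c(OC)c1 | intermediate
15 | (1R,2R)-2-(4-allyl-2,6-dimethoxyphenoxy)-1-(3,4,5-trimethoxyphenyl)propyl acetate | C=CCc1cc(OC)c(O[C@H](C)[C@H](OC(C)=O)c2cc(OC)c(OC)c(OC)c2)c(OC)c1 | target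

**Totals**

Total step count: 10. Longest linear sequence: 10 steps (1 → 15).

**Steps most likely to fail**

Step 8 (Proposed new method). Hydrogen may be delivered to both olefin faces, because an aryloxy group on C8 exerts less allylic 1,2-strain than a carbon substituent. A rhodium hydride may also isomerise the allylic alcohol to the α-aryloxy ketone, or adventitious acid may hydrolyse the enol ether. The fallback uses known chemistry, sets out from 6 and sets C8 by a stereospecific substitution. Reduction of 6 with i-Bu2AlH in CH2Cl2 at −78 °C would give (R)-2-(tert-butyldimethylsilyloxy)-2-(3,4,5-trimethoxyphenyl)acetaldehyde F1, used at once. Addition of MeMgBr in Et2O at −78 °C under Felkin–Anh control is expected to give mainly (1R,2S)-1-(tert-butyldimethylsilyloxy)-1-(3,4,5-trimethoxyphenyl)propan-2-ol F2, which is separated from its C2 epimer. Mitsunobu etherification of F2 with phenol 8 (PPh3, DIAD, toluene) inverts C2 and should give tert-butyldimethylsilyl (1R,2R)-2-(4-bromo-2,6-dimethoxyphenoxy)-1-(3,4,5-trimethoxyphenyl)propyl ether F3. TBAF in THF then removes the silyl group and the route is rejoined at 12.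

Step 6 (key step). Cycloaddition may be slow at a carbonyl flanked by the silyloxy-bearing C7 and the 2,6-dimethoxyaryl group, so that the titanium reagent decays first. The titanium adduct may expel aryloxide instead of titanocene oxide, or the enol ether may hydrolyse during isolation. The fallback brings C9 in as a methyl group from the chiral pool and sets out from 8. Mitsunobu reaction of 8 with ethyl (S)-lactate (PPh3, DIAD, THF) should give, with inversion, ethyl (R)-2-(4-bromo-2,6-dimethoxyphenoxy)propanoate F4. Reduction with i-Bu2AlH in toluene at −78 °C gives (R)-2-(4-bromo-2,6-dimethoxyphenoxy)propanal F5. Addition of Grignard reagent 3 (made from 1 as in step 1) with MgBr2·OEt2 in CH2Cl2 at −78 °C, under chelation control through the aldehyde and ether oxygens, is expected to favour the threo adduct. After separation from the erythro epimer this adduct is compound 12, where the route is rejoined.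

Step 5. The C7 configuration may erode through enolisation or ketene formation of the activated acyl species, and the acyl group may migrate to the N-acylurea before the hindered phenol reacts. The fallback forms the aryl ester before C7 becomes a stereocentre and sets out from 4. Saponification of 4 (LiOH, THF/H2O, then dilute HCl) gives 2-oxo-2-(3,4,5-trimethoxyphenyl)acetic acid F6. Esterification with 8 (DCC, DMAP, CH2Cl2) gives 4-bromo-2,6-dimethoxyphenyl 2-oxo-2-(3,4,5-trimethoxyphenyl)acetate F7. Transfer hydrogenation as in step 2 (RuCl(p-cymene)[(S,S)-TsDPEN], HCO2H/Et3N, CH2Cl2) should give 4-bromo-2,6-dimethoxyphenyl (R)-2-hydroxy-2-(3,4,5-trimethoxyphenyl)acetate F8. Silylation with TBSOTf and 2,6-lutidine at −78 °C returns to 9.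

**Further compounds**

F1 | step 8 | (R)-2-(tert-butyldimethylsilyloxy)-2-(3,4,5-trimethoxyphenyl)acetaldehyde | O=C[C@H](O[Si](C)(C)C(C)(C)C)c1cc(OC)c(OC)c(OC)c1
F2 | step 8 | (1R,2S)-1-(tert-butyldimethylsilyloxy)-1-(3,4,5-trimethoxyphenyl)propan-2-ol | O[C@@H](C)[C@H](O[Si](C)(C)C(C)(C)C)c1cc(OC)c(OC)c(OC)c1
F3 | step 8 | tert-butyldimethylsilyl (1R,2R)-2-(4-bromo-2,6-dimethoxyphenoxy)-1-(3,4,5-trimethoxyphenyl)propyl ether | COc1cc(Br)cc(OC)c1O[C@H](C)[C@H](O[Si](C)(C)C(C)(C)C)c1cc(OC)c(OC)c(OC)c1
F4 | step 6 | ethyl (R)-2-(4-bromo-2,6-dimethoxyphenoxy)propanoate | COc1cc(Br)cc(OC)c1O[C@H](C)C(=O)OCC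
F5 | step 6 | (R)-2-(4-bromo-2,6-dimethoxyphenoxy)propanal | COc1cc(Br)cc(OC)c1O[C@H](C)C=O
F6 | step 5 | 2-oxo-2-(3,4,5-trimethoxyphenyl)acetic acid | OC(=O)C(=O)c1cc(OC)c(OC)c(OC)c1
F7 | step 5 | 4-bromo-2,6-dimethoxyphenyl 2-oxo-2-(3,4,5-trimethoxyphenyl)acetate | COc1cc(Br)cc(OC)c1OC(=O)C(=O)c1cc(OC)c(OC)c(OC)c1
F8 | step 5 | 4-bromo-2,6-dimethoxyphenyl (R)-2-hydroxy-2-(3,4,5-trimethoxyphenyl)acetate | COc1cc(Br)cc(OC)c1OC(=O)[C@H](O)c1cc(OC)c(OC)c(OC)c1
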